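**Retrosynthetic overview**

1. Target ⇐ 3-O-acetylation, enyne metathesis with ethylene and desilylation of a terminal alkyne. The alkyne ⇐ cis-fused γ-lactone (C-12 to O-8), made by axial C-9 alkylation of a Δ6-8-ketone (side chain trans to the C-10 methyl) and cationic lactonisation onto an 8(17)-methylene group (C-8).
2. Decalin ⇐ key step: ring A is closed last on a ring-B cyclohexene by stitching the two carbons of benzyl acrylate between C-10 and C-3 (C-1–C-10 by radical conjugate addition, C-2–C-3 by aldol). The ester carbon is then excised and C-3 is set by hydride reduction.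
3. Enabling feature: in ring A the unsubstituted C-1–C-2 ethano unit is flanked by the methyl-bearing quaternary C-10 (a tertiary radical site, unmasked from the ring-B C-9=C-10 alkene) and by the oxygenated C-3 next to quaternary C-4 (a non-enolisable aldehyde).
4. Alkene aldehyde ⇐ Ireland–Claisen rearrangement (C-9 carbinol → C-5), iodolactone-directed alkylation (C-4) and zinc fragmentation, starting from 1,4-dioxaspiro[4.5]decan-6-one.
5. Ring order: ring B is purchased, a temporary γ-lactone ring is used twice (for C-4, then for C-8), and ring A is formed in step 10.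

Key step: step 10

Remark: labdane numbering (C-1 to C-20) is used for all intermediates, and the oxazaborolidine enantiomer in step 3 is chosen on the assumption that the 2-methylalkenyl arm of the enone behaves as the larger carbonyl substituent.

**Route**

Step 1
Reactants: 1 1,4-dioxaspiro[4.5]decan-6-one
Product: 3 7-methyl-1,4-dioxaspiro[4.5]decan-6-one (racemic), via lithium enolate 2 (not isolated)
Conditions: LiN(i-Pr)2, THF, −78 °C; MeI, −78 °C to 0 °C
Reagents that add atoms: iodomethane, CI
Why: Kinetic enolate alkylation; the ketone can enolise only away from the ketal carbon, so methylation is regiospecific, and the new stereocentre is erased in step 2.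

Step 2
Reactants: 3 7-methyl-1,4-dioxaspiro[4.5]decan-6-one
Product: 4 7-methyl-1,4-dioxaspiro[4.5]dec-7-en-6-one
Conditions: IBX, DMSO/toluene, 70 °C
Reagents that add atoms: none
Why: IBX-mediated α,β-dehydrogenation through the only possible enol should give the endocyclic 2-methyl enone.

Step 3
Reactants: 4 7-methyl-1,4-dioxaspiro[4.5]dec-7-en-6-one
Product: 5 (6S)-7-methyl-1,4-dioxaspiro[4.5]dec-7-en-6-ol
Conditions: (S)-2-methyl-CBS-oxazaborolidine (20 mol %), BH3·SMe2, THF, −20 °C; MeOH quench
Reagents that add atoms: none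
Why: Corey–Bakshi–Shibata 1,2-reduction; the catalyst delivers hydride to one carbonyl face and sets the allylic carbinol (labdane C-9) as S.

Step 4
Reactants: 5 (6S)-7-methyl-1,4-dioxaspiro[4.5]dec-7-en-6-ol
Product: 6 (6S)-7-methyl-1,4-dioxaspiro[4.5]dec-7-en-6-yl propanoate
Conditions: (EtCO)2O, Et3N, DMAP (cat.), CH2Cl2, rt
Reagents that add atoms: propanoic anhydride, CCC(=O)OC(=O)CC
Why: Nucleophile-catalysed acylation of the secondary allylic alcohol; no stereocentre is touched.

Step 5
Reactants: 6 (6S)-7-methyl-1,4-dioxaspiro[4.5]dec-7-en-6-yl propanoate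
Product: 9 2-[(8R)-7-methyl-1,4-dioxaspiro[4.5]dec-6-en-8-yl]propanoic acid (C-2 epimer mixture), via silyl ketene acetal 7 (not isolated), via trimethylsilyl ester 8 (not isolated)
Conditions: LiN(i-Pr)2, Me3SiCl, THF, −78 °C, then rt to 60 °C; aq. NaOH, then pH 4 buffer
Reagents that add atoms: none
Why: Ireland–Claisen rearrangement; the suprafacial [3,3] shift forms the C-4–C-5 bond on the ring face that carried the oxygen, so the carbinol configuration is transferred to C-5, and the C-4 epimers converge in step 7.

Step 6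
Reactants: 9 2-[(8R)-7-methyl-1,4-dioxaspiro[4.5]dec-6-en-8-yl]propanoic acid
Product: 10 iodolactone: γ-lactone from the carboxyl group to C-10, cis-fused to ring B, iodine at C-9 trans to the lactone oxygen, C-8 dioxolane retained (3aR,7R,7aS in benzofuranone numbering; C-4 epimer mixture)
Conditions: I2, NaHCO3, MeCN/H2O, 0 °C
Reagents that add atoms: iodine, II
Why: Iodolactonisation; 5-exo attack of the carboxylate on the more substituted C-10 of the iodonium ion gives the cis-fused lactone with anti iodide, a temporary ring for control of C-4.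

Step 7
Reactants: 10 iodolactone
Product: 12 C-4 quaternary iodolactone: as 10, with 4-methyl and 4-[(triisopropylsilyloxy)methyl], the silyloxymethyl group cis to H-5 (3S,3aR,7R,7aS in benzofuranone numbering), via lithium enolate 11 (not isolated)
Conditions: LiN(i-Pr)2, THF, −78 °C; (i-Pr)3SiOCH2Cl, −78 °C to −40 °C
Reagents that add atoms: (triisopropylsiloxy)methyl chloride, ClCO[Si](C(C)C)(C(C)C)C(C)C
Why: Lactone enolate alkylation with a chloromethyl ether; the electrophile should enter the convex face of the cis-fused bicycle (syn to H-5, anti to ring B), which sets quaternary C-4, and the C-9 iodide has no β-hydrogen to lose.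

Step 8
Reactants: 12 C-4 quaternary iodolactone
Product: 13 lactol of 12 (anomer mixture)
Conditions: i-Bu2AlH, CH2Cl2, −78 °C
Reagents that add atoms: none
Why: Partial reduction of the lactone to the lactol by a hindered aluminium hydride at low temperature; no stereocentre of consequence is formed.

Step 9
Reactants: 13 lactol
Product: 14 (2S)-2-methyl-2-[(8S)-7-methyl-1,4-dioxaspiro[4.5]dec-6-en-8-yl]-3-[(triisopropylsilyl)oxy]propanal
Conditions: Zn dust (activated), THF/H2O, 50 °C, sonication
Reagents that add atoms: none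
Why: Vasella-type reductive fragmentation; zinc insertion into the C-9–I bond and β-elimination of the lactol oxygen restore the C-9=C-10 alkene and release the non-enolisable C-3 aldehyde.

Step 10
Reactants: 14 alkene aldehyde; 15 benzyl acrylate
Product: 18 benzyl 8,8-(ethylenedioxy)-3-hydroxy-4,10-dimethyl-4-[(triisopropylsilyloxy)methyl]-trans-decalin-2-carboxylate (C-4, C-5 and C-10 as in the target; C-2/C-3 diastereomer mixture), via tertiary C-10 radical 16 (not isolated), via ester enolate 17 (not isolated)
Conditions: Fe(acac)3 (0.5 equiv), PhSiH3 (2.5 equiv), benzyl acrylate (3 equiv), EtOH/ethylene glycol, 60 °C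
Reagents that add atoms: none
Why: The trivalent iron hydride generated from Fe(acac)3 and PhSiH3 transfers a hydrogen atom to C-9 of the trisubstituted alkene, the tertiary C-10 radical 16 adds to benzyl acrylate (C-1–C-10 bond), and the α-ester radical is reduced by divalent iron to enolate 17, which closes the C-2–C-3 bond by intramolecular aldol addition to the aldehyde (radical–polar crossover). The closest known reaction type is the iron-catalysed, hydrogen-atom-transfer-initiated conjugate addition/aldol annulation of alkene aldehydes with unsaturated carbonyl acceptors, an established entry to trans-decalins with angular methyl groups. Ring A is closed by an intermolecular Giese addition followed by a 6-(enolexo)-exo-trig aldol through a chair-like transition state, which fuses it trans to ring B. The quaternary C-10 centre is controlled by the adjacent C-5 stereocentre: the acceptor should approach the cyclohexyl radical anti to the bulky tert-alkyl C-4 substituent, so that C-1 ends trans to C-4 and the methyl group trans to H-5. The C-2 and C-3 centres should form with equatorial ester and hydroxyl groups, but the route does not depend on them, since C-2 loses its ester and C-3 is reset in steps 11 to 13. The step needs hydrogen atom transfer to the electron-rich alkene in preference to the acrylate and Giese addition faster than radical reduction, which the nucleophilic tertiary radical and the excess of acceptor secure, and the quaternary C-4 keeps the aldehyde from enolising.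

Step 11
Reactants: 18 annulated β-hydroxy ester
Product: 19 benzyl 8,8-(ethylenedioxy)-4,10-dimethyl-3-oxo-4-[(triisopropylsilyloxy)methyl]-trans-decalin-2-carboxylate (C-2 epimers and enol)
Conditions: Dess–Martin periodinane, NaHCO3, CH2Cl2, rt
Reagents that add atoms: none
Why: Dess–Martin oxidation of the secondary alcohol converges all C-2/C-3 diastereomers to one β-keto ester.

Step 12
Reactants: 19 β-keto benzyl ester
Product: 21 8,8-(ethylenedioxy)-4,10-dimethyl-4-[(triisopropylsilyloxy)methyl]-trans-decalin-3-one (C-4, C-5, C-10 as in the target), via β-keto acid 20 (not isolated)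
Conditions: H2 (1 atm), Pd/C, EtOAc, rt; then toluene, 80 °C
Reagents that add atoms: none
Why: Hydrogenolysis of the benzyl ester and thermal decarboxylation of the β-keto acid remove the activating carbon and leave C-2 as a methylene group.

Step 13
Reactants: 21 3-ketone
Product: 22 8,8-(ethylenedioxy)-4,10-dimethyl-4-[(triisopropylsilyloxy)methyl]-trans-decalin-3-ol, 3-OH equatorial and cis to the C-10 methyl (as in the target)
Conditions: NaBH4, MeOH, 0 °C
Reagents that add atoms: none
Why: Borohydride reduction; axial hydride attack on the 3-ketone next to quaternary C-4, away from the axial C-4 methyl, should give the equatorial alcohol, as is general for 4,4-disubstituted 3-keto trans-decalins.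

Step 14
Reactants: 22 3-alcohol
Product: 23 3-pivalate of 22
Conditions: t-BuCOCl, pyridine, DMAP, CH2Cl2, 40 °C
Reagents that add atoms: pivaloyl chloride, CC(C)(C)C(Cl)=O
Why: Acylation; the pivalate has no α-hydrogen, withstands the amide base, acid and hydrogenation steps ahead, and is removed without an extra step in step 21.

Step 15
Reactants: 23 3-pivalate ketal
Product: 24 4,10-dimethyl-3-(pivaloyloxy)-4-[(triisopropylsilyloxy)methyl]-trans-decalin-8-one
Conditions: PPTS, acetone/H2O, 60 °C
Reagents that add atoms: water, O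
Why: Acid-catalysed hydrolysis of the dioxolane under conditions that spare the silyl ether and the pivalate.

Step 16
Reactants: 24 8-ketone
Product: 25 Δ6-8-ketone (4,10-dimethyl-3-(pivaloyloxy)-4-[(triisopropylsilyloxy)methyl]-trans-octal-6-en-8-one)
Conditions: IBX, DMSO/toluene, 75 °C
Reagents that add atoms: none
Why: IBX dehydrogenation; only the C-7 side has a β-hydrogen (C-10 is quaternary), so the Δ6 enone is the only possible product and C-7 is thereby blocked against enolisation.

Step 17
Reactants: 25 Δ6-8-ketone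
Product: 27 9-[(tert-butoxycarbonyl)methyl] Δ6-8-ketone, side chain axial and trans to the C-10 methyl (as in the target), via lithium dienolate 26 (not isolated)
Conditions: LiN(i-Pr)2, THF, −78 °C; BrCH2CO2t-Bu, DMPU, −78 °C to −40 °C
Reagents that add atoms: tert-butyl bromoacetate, CC(C)(C)OC(=O)CBr
Why: α′-Alkylation of the cross-conjugated lithium dienolate; C-9 is the only α′ position and the electrophile should add axially, anti to the axial C-10 methyl, which sets C-9 under kinetic control.

Step 18
Reactants: 27 alkylated enone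
Product: 28 saturated 8-keto tert-butyl ester (C-9 unchanged)
Conditions: H2 (1 atm), Pd/C, EtOAc, rt; used without chromatography
Reagents that add atoms: none
Why: Heterogeneous hydrogenation of the conjugated C-6=C-7 bond under neutral conditions, which creates no stereocentre and should not epimerise C-9.

Step 19
Reactants: 28 saturated keto ester
Product: 29 8(17)-methylene tert-butyl ester
Conditions: Zn, CH2Br2, TiCl4 (Lombardo reagent), THF/CH2Cl2, 0 °C to rt
Reagents that add atoms: dibromomethane, BrCBr
Why: Lombardo methylenation; the non-basic titanium–zinc reagent converts the hindered ketone without epimerising the adjacent axial C-9 centre and leaves both esters alone.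

Step 20
Reactants: 29 methylene ester
Product: 31 cis-fused γ-lactone (C-12 carbonyl to O-8), C-8 methyl axial and O-8 cis to the C-9 arm (as in the target), 3-pivalate and silyl ether retained, via unsaturated acid 30 (not isolated)
Conditions: CF3CO2H, CH2Cl2, 0 °C
Reagents that add atoms: none
Why: Acid-mediated tert-butyl ester cleavage and Markovnikov lactonisation; the C-8 cation is trapped by the carboxyl group on the axial C-9 arm, which can reach only one face, so C-8 is set with oxygen cis to C-11 and the new methyl trans to it.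

Step 21
Reactants: 31 γ-lactone pivalate
Product: 32 γ-lactol (12-hydroxy-8,12-epoxide) with free 3-OH (anomer mixture)
Conditions: i-Bu2AlH (4 equiv), CH2Cl2, −78 °C
Reagents that add atoms: none
Why: Aluminium hydride reduction; the lactone stops at the lactol at low temperature and the pivalate is cleaved reductively in the same operation.

Step 22
Reactants: 32 γ-lactol
Product: 34 δ-lactol (13-hydroxy-8,13-epoxide; anomer mixture), via enol ether 33 (not isolated)
Conditions: Ph3P(CH2OMe)Cl, KN(SiMe3)2 (excess), THF, 0 °C to rt; then 1 M aq. HCl, THF, rt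
Reagents that add atoms: (methoxymethyl)triphenylphosphonium chloride, COC[P+](c1ccccc1)(c1ccccc1)c1ccccc1.[Cl-]; water, O
Why: Wittig methoxymethylenation of the ring-opened hydroxy aldehyde and hydrolysis of the enol ether give a one-carbon homologation, and the new aldehyde recloses on the C-8 hydroxyl as a six-membered lactol.

Step 23
Reactants: 34 δ-lactol
Product: 35 terminal alkyne (C-13≡C-14) with free 3-OH and 8-OH, 18-O-triisopropylsilyl
Conditions: dimethyl (1-diazo-2-oxopropyl)phosphonate, K2CO3, MeOH, rt
Reagents that add atoms: dimethyl (1-diazo-2-oxopropyl)phosphonate, COP(=O)(OC)C(=[N+]=[N-])C(C)=O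
Why: Ohira–Bestmann (Seyferth–Gilbert) homologation of the lactol aldehyde to the terminal alkyne under mild base.

Step 24
Reactants: 35 alkyne diol
Product: 36 3-acetate of 35
Conditions: Ac2O, pyridine, rt
Reagents that add atoms: acetic anhydride, CC(=O)OC(C)=O
Why: Acetylation; only the secondary 3-OH reacts, since the tertiary 8-OH is inert under these conditions and O-18 is silylated.

Step 25
Reactants: 36 alkyne acetate
Product: 37 18-O-triisopropylsilyl ether of the target (2-substituted buta-1,3-diene side chain)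
Conditions: ethylene (1 atm), second-generation Grubbs catalyst RuCl2(=CHPh)(PCy3)(H2IMes) (10 mol %), toluene, 80 °C
Reagents that add atoms: ethylene, C=C
Why: Enyne cross-metathesis of a terminal alkyne with ethylene gives the 2-substituted 1,3-diene directly and tolerates the acetate and the tertiary alcohol.

Step 26
Reactants: 37 silyl ether
Product: 38 target, CNP0313672.1
Conditions: HF·pyridine, pyridine, THF, 0 °C to rt
Reagents that add atoms: none
Why: Buffered fluoride desilylation under mildly acidic conditions frees the primary alcohol while disfavouring migration of the 3-acetate and leaving the diene and the tertiary alcohol untouched.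

**Compound list**

1 | 1,4-dioxaspiro[4.5]decan-6-one | O=C1CCCCC12OCCO2 | starting material
2 | lithium enolate of 1 | [Li+].[O-]C1=CCCCC12OCCO2 | intermediate
3 | 7-methyl-1,4-dioxaspiro[4.5]decan-6-one (racemic) | CC1CCCC2(OCCO2)C1=O | intermediate
4 | 7-methyl-1,4-dioxaspiro[4.5]dec-7-en-6-one | CC1=CCCC2(OCCO2)C1=O | intermediate
5 | (6S)-7-methyl-1,4-dioxaspiro[4.5]dec-7-en-6-ol | O[C@H]1C(C)=CCCC12OCCO2 | intermediate
6 | (6S)-7-methyl-1,4-dioxaspiro[4.5]dec-7-en-6-yl propanoate | CCC(=O)O[C@H]1C(C)=CCCC12OCCO2 | intermediate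
7 | trimethylsilyl ketene acetal of 6 | CC=C(O[Si](C)(C)C)O[C@H]1C(C)=CCCC12OCCO2 | intermediate
8 | trimethylsilyl ester of 9 | CC(C(=O)O[Si](C)(C)C)[C@H]1CCC2(OCCO2)C=C1C | intermediate
9 | 2-[(8R)-7-methyl-1,4-dioxaspiro[4.5]dec-6-en-8-yl]propanoic acid (C-2 epimers) | CC(C(=O)O)[C@H]1CCC2(OCCO2)C=C1C | intermediate
10 | iodolactone (γ-lactone to C-10, 9-iodo, 8-dioxolane; C-4 epimers) | CC1C(=O)O[C@]2(C)[C@@H](I)C3(OCCO3)CC[C@H]12 | intermediate
11 | lithium enolate of 10 | [Li+].CC1=C([O-])O[C@]2(C)[C@@H](I)C3(OCCO3)CC[C@H]12 | intermediate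
12 | C-4 quaternary iodolactone (4-methyl, 4-silyloxymethyl cis to H-5) | C[C@]1(CO[Si](C(C)C)(C(C)C)C(C)C)C(=O)O[C@]2(C)[C@@H](I)C3(OCCO3)CC[C@H]12 | intermediate
13 | lactol of 12 | C[C@]1(CO[Si](C(C)C)(C(C)C)C(C)C)C(O)O[C@]2(C)[C@@H](I)C3(OCCO3)CC[C@H]12 | intermediate
14 | (2S)-2-methyl-2-[(8S)-7-methyl-1,4-dioxaspiro[4.5]dec-6-en-8-yl]-3-[(triisopropylsilyl)oxy]propanal | O=C[C@](C)(CO[Si](C(C)C)(C(C)C)C(C)C)[C@H]1CCC2(OCCO2)C=C1C | intermediate
15 | benzyl acrylate | C=CC(=O)OCc1ccccc1 | starting material
16 | tertiary C-10 radical from 14 | O=C[C@](C)(CO[Si](C(C)C)(C(C)C)C(C)C)[C@H]1CCC2(OCCO2)C[C]1C | intermediate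
17 | benzyl ester enolate (Giese adduct) | O=C[C@](C)(CO[Si](C(C)C)(C(C)C)C(C)C)[C@H]1CCC2(OCCO2)C[C@]1(C)CC=C([O-])OCc1ccccc1 | intermediate
18 | annulated β-hydroxy benzyl ester (trans-decalin; C-2/C-3 mixture) | C1[C@]2(C)CC(C(=O)OCc3ccccc3)C(O)[C@](C)(CO[Si](C(C)C)(C(C)C)C(C)C)[C@H]2CCC14OCCO4 | intermediate
19 | β-keto benzyl ester | C1[C@]2(C)CC(C(=O)OCc3ccccc3)C(=O)[C@](C)(CO[Si](C(C)C)(C(C)C)C(C)C)[C@H]2CCC14OCCO4 | intermediate
20 | β-keto acid | C1[C@]2(C)CC(C(=O)O)C(=O)[C@](C)(CO[Si](C(C)C)(C(C)C)C(C)C)[C@H]2CCC14OCCO4 | intermediate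
21 | 3-ketone (8-dioxolane, 18-O-silyl) | C1[C@]2(C)CCC(=O)[C@](C)(CO[Si](C(C)C)(C(C)C)C(C)C)[C@H]2CCC14OCCO4 | intermediate
22 | 3-alcohol (equatorial) | C1[C@]2(C)CC[C@@H](O)[C@](C)(CO[Si](C(C)C)(C(C)C)C(C)C)[C@H]2CCC14OCCO4 | intermediate
23 | 3-pivalate | C1[C@]2(C)CC[C@@H](OC(=O)C(C)(C)C)[C@](C)(CO[Si](C(C)C)(C(C)C)C(C)C)[C@H]2CCC14OCCO4 | intermediate
24 | 8-ketone | C1[C@]2(C)CC[C@@H](OC(=O)C(C)(C)C)[C@](C)(CO[Si](C(C)C)(C(C)C)C(C)C)[C@H]2CCC1=O | intermediate
25 | Δ6-8-ketone | C1[C@]2(C)CC[C@@H](OC(=O)C(C)(C)C)[C@](C)(CO[Si](C(C)C)(C(C)C)C(C)C)[C@H]2C=CC1=O | intermediate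
26 | lithium dienolate of 25 | [Li+].[O-]C1=C[C@]2(C)CC[C@@H](OC(=O)C(C)(C)C)[C@](C)(CO[Si](C(C)C)(C(C)C)C(C)C)[C@H]2C=C1 | intermediate
27 | 9-[(tert-butoxycarbonyl)methyl] Δ6-8-ketone | CC(C)(C)OC(=O)C[C@@H]1[C@]2(C)CC[C@@H](OC(=O)C(C)(C)C)[C@](C)(CO[Si](C(C)C)(C(C)C)C(C)C)[C@H]2C=CC1=O | intermediate
28 | saturated 8-keto tert-butyl ester | CC(C)(C)OC(=O)C[C@@H]1[C@]2(C)CC[C@@H](OC(=O)C(C)(C)C)[C@](C)(CO[Si](C(C)C)(C(C)C)C(C)C)[C@H]2CCC1=O | intermediate
29 | 8(17)-methylene tert-butyl ester | CC(C)(C)OC(=O)C[C@@H]1[C@]2(C)CC[C@@H](OC(=O)C(C)(C)C)[C@](C)(CO[Si](C(C)C)(C(C)C)C(C)C)[C@H]2CCC1=C | intermediate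
30 | 8(17)-methylene carboxylic acid | OC(=O)C[C@@H]1[C@]2(C)CC[C@@H](OC(=O)C(C)(C)C)[C@](C)(CO[Si](C(C)C)(C(C)C)C(C)C)[C@H]2CCC1=C | intermediate
31 | cis-fused γ-lactone (12,8-olide) | O=C1C[C@@H]2[C@]3(C)CC[C@@H](OC(=O)C(C)(C)C)[C@](C)(CO[Si](C(C)C)(C(C)C)C(C)C)[C@H]3CC[C@]2(C)O1 | intermediate
32 | γ-lactol with free 3-OH | OC1C[C@@H]2[C@]3(C)CC[C@@H](O)[C@](C)(CO[Si](C(C)C)(C(C)C)C(C)C)[C@H]3CC[C@]2(C)O1 | intermediate
33 | methyl enol ether (E/Z) | COC=CC[C@@H]1[C@]2(C)CC[C@@H](O)[C@](C)(CO[Si](C(C)C)(C(C)C)C(C)C)[C@H]2CC[C@]1(C)O | intermediate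
34 | δ-lactol (13-hydroxy-8,13-epoxide) | OC1CC[C@@H]2[C@]3(C)CC[C@@H](O)[C@](C)(CO[Si](C(C)C)(C(C)C)C(C)C)[C@H]3CC[C@]2(C)O1 | intermediate
35 | terminal alkyne diol, 18-O-silyl | C#CCC[C@@H]1[C@]2(C)CC[C@@H](O)[C@](C)(CO[Si](C(C)C)(C(C)C)C(C)C)[C@H]2CC[C@]1(C)O | intermediate
36 | alkyne 3-acetate | C#CCC[C@@H]1[C@]2(C)CC[C@@H](OC(C)=O)[C@](C)(CO[Si](C(C)C)(C(C)C)C(C)C)[C@H]2CC[C@]1(C)O | intermediate
37 | 18-O-triisopropylsilyl ether of the target | C=CC(=C)CC[C@@H]1[C@]2(C)CC[C@@H](OC(C)=O)[C@](C)(CO[Si](C(C)C)(C(C)C)C(C)C)[C@H]2CC[C@]1(C)O | intermediate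
38 | CNP0313672.1 (3R,4S,5S,8S,9R,10R in labdane numbering) | C=CC(=C)CC[C@@H]1[C@]2(C)CC[C@@H](OC(C)=O)[C@](C)(CO)[C@H]2CC[C@]1(C)O | target

**Totals**

Total step count: 26. Longest linear sequence: 26 steps (from 1; all partners are purchased).

**Steps most likely to fail**

Step 10. What may go wrong: the C-10 radical may be reduced before it adds to the acrylate, the enolate may be protonated before ring closure, or the intermolecular radical addition may show poor facial discrimination and give a cis-fused ring A. Fallback: setting out from 14, the two bonds are made one at a time. Addition of vinylmagnesium bromide (THF, −78 °C) to the aldehyde gives allylic alcohol F1 (C-2–C-3 bond). Dess–Martin oxidation gives vinyl ketone F2. An intramolecular iron-hydride-initiated radical conjugate addition (Fe(acac)3, PhSiH3, EtOH, 60 °C; 6-exo-trig attack of the C-10 radical on the enone terminus through a chair) then closes the C-1–C-10 bond. The route is rejoined at ketone 21.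

Step 17. What may go wrong: proton transfer from the bromoacetate to the hindered dienolate, O-alkylation, or epimerisation of C-9 to the equatorial isomer. Fallback: setting out from 25, the lithium dienolate is alkylated with allyl iodide, which is more reactive and has no acidic hydrogen, to give 9-allyl enone F3. Ozonolysis of the terminal alkene (O3, CH2Cl2/MeOH, −78 °C, then Me2S; the conjugated alkene reacts more slowly) gives aldehyde F4. Pinnick oxidation (NaClO2, NaH2PO4, 2-methylbut-2-ene) gives acid F5. Esterification with tert-butyl 2,2,2-trichloroacetimidate (BF3·OEt2 cat.) returns to 27.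

Step 20. What may go wrong: the C-8 cation may lose a proton to the 8,9-alkene and scramble C-9, or undergo hydride and methyl shifts, before the lactone closes, and the silyl ether may be lost in acid. Fallback: setting out from 29, the tert-butyl ester is cleaved without protic acid (Me3SiOTf, 2,6-lutidine, CH2Cl2, 0 °C) and unsaturated acid 30 is isolated. Iodolactonisation under kinetic, non-cationic conditions (I2, NaHCO3, MeCN, 0 °C) gives iodomethyl lactone F6, again with the oxygen delivered from the C-9 arm. Radical deiodination (Bu3SnH, AIBN, toluene, 80 °C) returns to 31.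

**Further compounds**

F1 | step 10 | allylic alcohol from 14 and vinylmagnesium bromide (C-3 epimers) | C=CC(O)[C@](C)(CO[Si](C(C)C)(C(C)C)C(C)C)[C@H]1CCC2(OCCO2)C=C1C
F2 | step 10 | vinyl ketone | C=CC(=O)[C@](C)(CO[Si](C(C)C)(C(C)C)C(C)C)[C@H]1CCC2(OCCO2)C=C1C
F3 | step 17 | 9-allyl Δ6-8-ketone | C=CC[C@@H]1[C@]2(C)CC[C@@H](OC(=O)C(C)(C)C)[C@](C)(CO[Si](C(C)C)(C(C)C)C(C)C)[C@H]2C=CC1=O
F4 | step 17 | 9-(2-oxoethyl) Δ6-8-ketone | O=CC[C@@H]1[C@]2(C)CC[C@@H](OC(=O)C(C)(C)C)[C@](C)(CO[Si](C(C)C)(C(C)C)C(C)C)[C@H]2C=CC1=O
F5 | step 17 | 9-(carboxymethyl) Δ6-8-ketone | OC(=O)C[C@@H]1[C@]2(C)CC[C@@H](OC(=O)C(C)(C)C)[C@](C)(CO[Si](C(C)C)(C(C)C)C(C)C)[C@H]2C=CC1=O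
F6 | step 20 | 17-iodo γ-lactone | O=C1C[C@@H]2[C@]3(C)CC[C@@H](OC(=O)C(C)(C)C)[C@](C)(CO[Si](C(C)C)(C(C)C)C(C)C)[C@H]3CC[C@]2(CI)O1
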